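**Retrosynthetic overview**
- Aryl–CH2 bond (made first): bromoarene 1 and (R)-propylene oxide 2, joined through Grignard reagent 3, give carbinol 4. Compound 2 is the only source of the stereocentre.
- Aryl–CH bond (key bond, made last): the benzylic C–H of 4 and the C5–H of arene 5 are joined at an anode through cation 6 to give target 7, with H2 as the only by-product.
- No ring is formed; both benzene rings are bought. The new benzylic carbon carries two identical aryl groups, so the carbinol carbon is the only stereocentre, and it is (R).

Assumption: the route has only two steps, so the closing risk ranking covers both of them instead of three.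

**Step 1**
Reactants: 1 1-bromo-2,4,5-trimethoxybenzene; 2 (R)-2-methyloxirane [(R)-propylene oxide]
Product: 4 (R)-1-(2,4,5-trimethoxyphenyl)propan-2-ol, via arylmagnesium bromide 3 (not isolated)
Conditions: Mg (1.2 equiv), cat. I2, THF, 45 °C; then CuI (10 mol %), 2 (1.3 equiv), −30 → 0 °C; H2O quench
Reagents that add atoms: none
Why: Copper-catalysed SN2 ring-opening of a terminal epoxide by an aryl Grignard reagent occurs at the unsubstituted CH2, so the C–O bond at the stereocentre is never broken and the (R) configuration of 2 is carried unchanged into 4.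

**Step 2**
Reactants: 4 (R)-1-(2,4,5-trimethoxyphenyl)propan-2-ol; 5 1,2,4-trimethoxybenzene
Product: 7 (R)-1,1-bis(2,4,5-trimethoxyphenyl)propan-2-ol, via benzylic cation 6 (not isolated)
Conditions: undivided cell, graphite felt(+)|Pt(−), +1.0 V vs SCE, 2.1 F mol−1; 5 (5 equiv), 2,6-lutidine (1 equiv), Bu4NPF6 (0.1 M), HFIP/CH2Cl2 (4:1), 3 Å MS, 0 °C, N2
Reagents that add atoms: none
Why: Proposed new method: a one-cell anodic dehydrogenative benzylic C(sp3)–H/aryl C(sp2)–H cross-coupling with cathodic H2 evolution, run next to a free carbinol — the alkylated ring of 4 should be about 0.1 V easier to oxidise than 5 (estimated), so hole transfer (direct or relayed by 5) lands on 4, lutidine removes the benzylic proton and a second electron transfer (ECE sequence) gives the 2,4-dimethoxy-stabilised cation 6, which stays alive in HFIP until 5 attacks through its most nucleophilic C5 position (Friedel–Crafts step, proton returned to the cathode via lutidinium); the weakly basic medium disfavours base-assisted Cα–Cβ fragmentation, C2 is never a reacting centre so its (R) configuration is retained, and C1 is not stereogenic; the closest known reaction type is the two-stage anodic benzylic C–H/aromatic C–H coupling through stabilised benzylic cation pools (and anodic benzylic substitution in HFIP), not yet shown as a single-cell process with an oxidisable arene partner or beside an unprotected carbinol stereocentre.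

**Compound list**
1 | 1-bromo-2,4,5-trimethoxybenzene | COc1cc(OC)c(Br)cc1OC | starting material
2 | (R)-2-methyloxirane [(R)-propylene oxide] | C[C@@H]1CO1 | starting material
3 | (2,4,5-trimethoxyphenyl)magnesium bromide | COc1cc(OC)c([Mg]Br)cc1OC | intermediate
4 | (R)-1-(2,4,5-trimethoxyphenyl)propan-2-ol | COc1cc(OC)c(C[C@@H](C)O)cc1OC | intermediate
5 | 1,2,4-trimethoxybenzene | COc1ccc(OC)c(OC)c1 | starting material
6 | (2R)-2-hydroxy-1-(2,4,5-trimethoxyphenyl)propan-1-ylium (benzylic cation) | COc1cc(OC)c([CH+][C@@H](C)O)cc1OC | intermediate
7 | (2R)-1,1-bis(2,4,5-trimethoxyphenyl)propan-2-ol | COc1cc(OC)c(C(c2cc(OC)c(OC)cc2OC)[C@@H](C)O)cc1OC | target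

**Total step count:** 2
**Longest linear sequence:** 2

**Steps most likely to fail (both steps, ranked)**

1. Step 2 (proposed new method) is the main risk. Four things can go wrong:
   - arene 5 is oxidised itself and homocouples to a hexamethoxybiphenyl;
   - the radical cations of 4 or 7 fragment at Cα–Cβ with loss of acetaldehyde;
   - cation 6 undergoes a 1,2-hydride shift to achiral 1-(2,4,5-trimethoxyphenyl)propan-2-one (this lowers yield, not ee);
   - product 7 is over-oxidised at high conversion.

   Fallback with known chemistry: it sets out from Grignard reagent 3 (made from 1 as in step 1) and comes back to the route at 7. Commercial methyl (R)-lactate is silylated (TBSCl, imidazole, DMF) to methyl (R)-2-[(tert-butyldimethylsilyl)oxy]propanoate F1. Double addition of 3 (2.3 equiv, THF, −40 → 0 °C) to the ester gives the tertiary carbinol (R)-2-[(tert-butyldimethylsilyl)oxy]-1,1-bis(2,4,5-trimethoxyphenyl)propan-1-ol F2. Ionic hydrogenation (Et3SiH, TFA, CH2Cl2, −20 °C) removes the doubly benzylic hydroxyl and gives tert-butyl{[(R)-1,1-bis(2,4,5-trimethoxyphenyl)propan-2-yl]oxy}dimethylsilane F3, and TBAF in THF releases 7. Both aryl–carbon bonds are then made by carbonyl addition, and the stereocentre comes from (R)-lactate without being touched.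

2. Step 1 is reliable chemistry, but the electron-rich bromide 1 may insert magnesium sluggishly, and magnesium bromide can open 2 to the bromohydrin instead of the aryl transfer.

   Fallback: it sets out from 5 and comes back to the route at 4. Friedel–Crafts acylation of 5 at C5 with commercial (R)-2-acetoxypropanoyl chloride (SnCl4, CH2Cl2, −20 °C) gives (R)-1-oxo-1-(2,4,5-trimethoxyphenyl)propan-2-yl acetate F4. Et3SiH in TFA reduces the electron-rich aryl ketone to the methylene compound (R)-1-(2,4,5-trimethoxyphenyl)propan-2-yl acetate F5, and K2CO3 in MeOH removes the acetate to give 4. The aryl–carbon bond is then made by acylation instead of epoxide opening; the ee of F4 and F5 must be checked because the α-acyloxy ketone can enolise.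

**Further compounds**
F1 | step 2 | methyl (R)-2-[(tert-butyldimethylsilyl)oxy]propanoate | C[C@@H](O[Si](C)(C)C(C)(C)C)C(=O)OC
F2 | step 2 | (R)-2-[(tert-butyldimethylsilyl)oxy]-1,1-bis(2,4,5-trimethoxyphenyl)propan-1-ol | C[C@@H](O[Si](C)(C)C(C)(C)C)C(O)(c1cc(OC)c(OC)cc1OC)c1cc(OC)c(OC)cc1OC
F3 | step 2 | tert-butyl{[(R)-1,1-bis(2,4,5-trimethoxyphenyl)propan-2-yl]oxy}dimethylsilane | C[C@@H](O[Si](C)(C)C(C)(C)C)C(c1cc(OC)c(OC)cc1OC)c1cc(OC)c(OC)cc1OC
F4 | step 1 | (R)-1-oxo-1-(2,4,5-trimethoxyphenyl)propan-2-yl acetate | C[C@@H](OC(C)=O)C(=O)c1cc(OC)c(OC)cc1OC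
F5 | step 1 | (R)-1-(2,4,5-trimethoxyphenyl)propan-2-yl acetate | C[C@@H](OC(C)=O)Cc1cc(OC)c(OC)cc1OC
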